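Watch the share, not the yield.

| flask | starting material | coupling partner | remark | time |
|---|---|---|---|---|
| ash | 0.050 M (in portions, 3) | 0.15 M | the very flask that is asked about, followed so far; portions every 4.0 h |  |
| oak | 0.075 M (in portions, 3) | 0.15 M | run made earlier; portions every 4.0 h |  |
| flask | 0.050 M (in portions, 3) | 0.150 M | the portions of starting material follow each other after 4.0 h, the first at the start | 15 d |

ash run (percent of the starting material charged)

| time / h | target / % | isomer of the product / % |
|---|---|---|
| 5.00 | 3.2 | 1.6 |
| 10.0 | 12.2 | 1.7 |
| 15.0 | 20.3 | 4.6 |
| 20.0 | 31.6 | 8.3 |
| 25.0 | 37.9 | 12.1 |
| 30.0 | 45.0 | 13.3 |

oak run (percent of the starting material charged)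

| time / d | target / % | isomer of the product / % |
|---|---|---|
| 0.500 | 15.3 | 2.4 |
| 0.833 | 27.8 | 8.3 |
| 1.25 | 38.8 | 11.1 |
| 2.00 | 51.7 | 16.4 |
| 4.00 | 67.4 | 22.7 |
| 6.00 | 71.2 | 24.0 |

(each reading ± 1 percentage point)

- amount of target at 15 d, in percent of the starting material charged
- amount of isomer of the product at 15 d, in percent of the starting material charged

I ask first what the end state of the ash flask must be, and I build it up one process at a time. With the main step on its own, starting material and coupling partner give target one to one. Ash holds 0.150 M of coupling partner against 0.050 M of starting material, so starting material is the limiting reagent, and the ceiling is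

C = smaller charge / charge of starting material = 100%

Next I add the isomerisation. Oak's last readings give target as a share of target plus isomer of the product:

S = target / (target + isomer of the product) = 74.8%

This share S of target in the combined product is a reading and carries the scatter. It stands at 74.8% two days earlier, so I take it as level. Target falls from C to C × S:

target = 74.8%, isomer of the product = 25.2%

Then come the remaining steps, and with them I ask how fast that end state is approached. Oak's gap to full conversion goes from 9.90% to 4.80% in the interval between those readings, a halving time of 1.91 d. Continued to 15 d at that halving time, I estimate the gap at 0.185%, far smaller than the 4.80% of oak's last reading. At the same moment, 30.0 h, the combined product read in ash is higher than that read in oak, 58.3% against 49.9%. So I leave my number as it stands.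

The forecast gives 73.5% target, below my figure, and 25% isomer of the product, holding that “Isomerisation therefore looks like a fast equilibrium”.

The flask gives 74.1% target and 25.9% isomer of the product.

    starting material + coupling partner ⇌ intermediate (K = 110 M⁻¹, k = 0.0160 M⁻¹ min⁻¹)
    intermediate ⇌ target + released group (K = 0.00380 M, k = 0.00140 min⁻¹)
    released group → by-product carried off (k = 0.00870 min⁻¹)
    target ⇌ isomer of the product (K = 0.350, k = 0.00140 min⁻¹)

The flask's combined product of >99.9%, times S, makes 74.8% target, and S remains a reading that carries the scatter. In this flask half the turnover of the carrying-off of released group is done by 1.18 d, far earlier than the 15 d asked, and left ten times as long it still holds 74.1% target.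

The neighbour charged with 0.20 M of starting material has 0.750 equiv of coupling partner, so C = 75.0%, and C × S gives 56.1% target and 18.9% isomer of the product. Computed, it holds 55.1% and 19.3%, with 0.15% of its coupling partner and 25% of its starting material left.

All runs come from a simulation with constants of no real substance; noise was put on by code.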